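The number is 0.235 in the larch run and 0.222 in the alder run, though G was charged at 13 mM in one and 52 mM in the other. I carry their mean, 0.229, as the peak return, the ratio of D to L at the highest reading divided by the charge of G per charge of L, and it belongs to the 0.19 mM of Q that both runs share.

common to all: L 20 mM; Q 0.19 mM

| charge | G | remark | time |
|---|---|---|---|
| larch | 13 mM | run made earlier |  |
| alder | 52 mM | run made earlier |  |
| flask | 26.0 mM |  | 3.0 h |

| run | time / h | D / % | L / % |
|---|---|---|---|
| larch | 0.0833 | 9.0 | 91.9 |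
| larch | 0.167 | 12.8 | 87.6 |
| larch | 0.333 | 13.1 | 85.6 |
| larch | 0.667 | 9.9 | 89.9 |
| larch | 1.33 | 6.3 | 94.7 |
| larch | 2.50 | 0.7 | 97.4 |
| alder | 0.0833 | 21.3 | 77.4 |
| alder | 0.167 | 30.5 | 69.6 |
| alder | 0.333 | 37.1 | 64.2 |
| alder | 0.667 | 32.8 | 68.4 |
| alder | 1.33 | 19.5 | 80.5 |
| alder | 2.50 | 7.2 | 93.3 |

(each reading ± 1 percentage point)

* when, up to 3.0 h, the flask holds most D
* the amount of D, in percent of the L charged, at that time

I let one number serve for the height: the alder value, applied to the larch run, puts D at 12.4% beside the 13.1% read, a gap of 0.70 percentage points to hold against the scatter of 1 point. It carries no time, so I take the 0.333 h at which both runs read highest. D and L together read 98.7% and 101% there, so for this flask I reckon: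

D/L = 0.229 × 26.0/20 = 0.298

D = 22.9% of the L charged

The forecast says 22.5% (range 19.5% to 25.5%) at 0.3 h (range 0.2 h to 0.4 h), on this ground: “D therefore tracks the falling G after a quick rise”. My figure stands 0.40 points above its figure.

The flask holds most D at 0.299 h, namely 23.1% beside 76.9% of L, a peak return of 0.231.

    G + Q ⇌ Z (K = 58.0 M⁻¹, k = 12.2 M⁻¹ s⁻¹)
    L + Z ⇌ J (K = 7.60 M⁻¹, k = 9.88 M⁻¹ s⁻¹)
    J ⇌ Q + D (K = 0.0490 M, k = 13.6 s⁻¹)
    G → E (k = 3.74 × 10⁻⁴ s⁻¹)

At that time in the flask G stands at 53.5% of its charge, and the catalyst stands 52.6% as Q, 42.4% as Z and 4.96% as J. The turning of G into E runs on with a half-life of 0.51 h taken alone, G falls to 3.93% at 3.00 h, and D falls with it to 2.41%. The neighbour charged with 0.048 mM of Q reaches 16.1%, a peak return of 0.148 with L taken as the remainder.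

(All runs were computed with constants of no real substance, noise included.)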